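## Analysis of the target

Atoms are numbered as in a germacrane: C1–C10 the carbocycle, C11–C13 the lactone side chain (C13 the methylene carbon), C14 the methyl on C10, C15 the methyl on C4.

- Target 28 is a germacranolide whose ten-membered carbocycle is spanned by an ether oxygen between C5 and C10. The bridge divides it into two oxepanes, ring A (O, C10, C1, C2, C3, C4, C5) and ring B (O, C5, C6, C7, C8, C9, C10).
- An α-methylene-γ-butyrolactone (C11–C13, closed on O8) is trans-fused to ring B at C7–C8, and O9 carries the isovalerate.
- The six stereocentres are C4 (S), C5 (R), C7 (R), C8 (R), C9 (S) and C10 (R). In ring B the substituents on C7, C8 and C9 alternate from face to face, and O9 is cis to C14.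
- The oxygen bridge is cis, with H5 and C14 on the same side. The bicycle is therefore a cis-decalin with oxygen inserted into the ring-fusion bond, and C15 lies on the side of the bridge oxygen.
- The α-methylene lactone (a Michael acceptor) and the ester exclude late organometallic or strongly basic steps. The tertiary C10–O ether and the trans-diol are acid-sensitive to different degrees.
- The hard points are the bridged medium ring, the fully substituted C10 next to oxygenated C9, and C4/C5, which are remote from the ring B triad and must be set in a ten-membered ring.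
- The strategy rests on this feature: C5–C10 with C14 and the three-carbon unit on C7 are the ring, methyl and isopropenyl group of carvone. C1–C4 is a four-carbon strap from C10 to C5, so the carbocycle is that cyclohexane enlarged through vinyl groups on C5 and C10, and the bridge oxygen is the C5 carbinol oxygen reattached to C10.

## Retrosynthetic reasoning

**Ester (28 to 26 and 27).** The O9–acyl bond is cut last. An isovalerate would not survive Grignard reagents, potassium hydride or hydride. The forward step must acylate a hindered hydroxyl beside quaternary C10 without touching the methylene lactone.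

**Lactone (26 to 24, through 25).** The O8–C12 bond is cut and O8/O9 are returned to one acetonide. A single acid treatment then frees both hydroxyls and closes the lactone. The forward step must choose O8 (five-membered, trans-fused) over O9 (bridged six-membered).

**Side-chain oxidation (24 to 23 to 21).** The acrylic acid is traced to the isopropenyl group by allylic oxidation. It is placed after the C1=C10 alkene has gone, so that the isopropenyl group is the only alkene present.

**Ether bridge (21 to 20 to 19).** The O–C10 bond is cut. The bridge oxygen is the C5 carbinol oxygen, added across C1=C10 from inside the ring. An iodonium ion is used instead of a proton because the isopropenyl group would protonate as easily. The forward step must bond O5 to C10, not C1, and give the cis bridge.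

**Carbinol (19 to 18).** C5 goes back to the ketone. The reduction has to deliver hydrogen to the outer face of the folded ring.

**Ring enlargement (18 to 14 and 15).** C2–C3 and C4–C15 are cut and C5–C10 is rejoined, which contracts the ten-membered ring to a cyclohexane. No macrocyclisation is needed and C7, C8 and C9 sit on a chair.

- The isomer of the carbinol matters. Because 28 is a cis-decalin with inserted oxygen, the rearrangement should pass through a cis-decalin-like chair. That requires the two vinyl groups of 14 to be cis, with the C5 vinyl axial.
- The trans isomer would react through a trans-decalin-like chair and expose the opposite faces of C4 and C5.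
- The cis isomer gives a (Z)-C1=C10 alkene. This is of no consequence, since both alkene carbons become sp3 in 21.

**Second vinyl group (14 to 13 and 8).** The C5–C4 bond is cut. In ketone 13 the axial C14 blocks the equatorial trajectory, so addition should give the cis-divinyl isomer that is wanted.

**Quaternary C10 and O9 (13 to 12 to 11 to 10 to 9 to 7 and 8).** The C10–C1 bond is traced to a 1,2-shift of a vinyl group from C5 onto an epoxide. One stereospecific event creates the quaternary centre, O9 and the C5 ketone, with vinyl anti to O9. This avoids enolate alkylation at C10 and any undirected oxidation of a ring alkene beside the isopropenyl group.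

**O8 and the enone (7 to 6 to 5 to 4 to 3 to 1).** O8 must be present before the shift. It is introduced by α′-hydroxylation of carvone through silyl dienol ether 2, trans to isopropenyl. A 1,3-transposition of the enone then moves the carbonyl to C5 and leaves the oxygenated carbon as C8. The transposition exchanges the two sides of the ring, so the starting material is (S)-carvone 1.

## Alternatives that were turned down

**Alternative 1:** radical closure of ring B with loss of a sulfonyl group.

- Disconnection: C6–C7, with the C11=C13 methylene arising in the same step.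
- Forward key step: cathodic reduction of the redox-active ester A1 releases the primary C6 radical. It adds 7-exo to C7 of the tethered acrylate, and the adduct radical expels a sulfonyl radical to give A2.
- For: the acrylate with its methylene is complete at once, so no late allylic oxidation is needed. C4, C5 and C10 are set on a simple oxepane and do not depend on medium-ring conformers. On both points it is stronger than the chosen route.
- Against: a 7-exo closure of a primary radical is slow against reduction or hydrogen abstraction. C7 is created in the closure with nothing fixing it relative to C8. The whole C6–C9 chain must be built on ring A by acyclic stereocontrol.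
- Comparison: the chosen route takes C7 from carvone and forms the ten-membered ring in one step from a six-membered ring. It pays with conformational control at C4 and C5.

**Alternative 2:** oxygen insertion into the ring-fusion bond of a eudesmanolide.

- Disconnection: O–C10.
- Forward key step: Criegee rearrangement of the C5 perester A3. C10 shifts from C5 to oxygen with retention and the bridgehead cation is captured as the ester A4.
- For: all stereocentres are set on a rigid trans-decalin, and retention in the shift secures C10 directly. This is stronger than the chosen route, where C10 follows from the C5 carbinol.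
- Against: C5 ends one oxidation level too high and must be reduced through a strained bridgehead oxocarbenium ion. The tertiary perester at a ring fusion is hard to make. The shift of C10 must beat those of C4 and C6. The lactone lacks C13, and the oxygenated decalin is itself long to make.
- Comparison: the chosen route delivers C5 as a secondary carbinol and keeps C11–C13 from the start.

**Alternative 3:** chromium-mediated allylation with lactonisation.

- Disconnection: C7–C8 and O–C12.
- Forward key step: a divalent chromium salt converts the allylic bromide in A5 into an allylchromium species. It adds through C7 to the C8 aldehyde, and the alkoxide closes onto the ester to give A6.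
- For: ring B and the methylene lactone form in one operation. This is the shortest end game and beats the chosen route on that point.
- Against: C7 and C8 are both made in a seven-membered ring closure, and the trans lactone fusion is not assured. The α-alkoxy aldehyde can epimerise at C9. Ring A must be prepared as in alternative 1.
- Comparison: the chosen route sets C8 and C9 on a six-membered ring by directed or stereospecific steps. It needs four more steps after the bridge is closed.

Key step: step 12

Remark on the chemistry: carbinol 14 is carried as the isomer with the two vinyl groups cis, so the C1=C10 alkene of 18 is Z; this geometry is not part of 28.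

## Route

Step 1
Reactants: 1 (S)-carvone
Product: 3 (5R,6R)-6-hydroxy-2-methyl-5-(prop-1-en-2-yl)cyclohex-2-en-1-one (O8 trans to isopropenyl), via trimethylsilyl dienol ether 2 (not isolated)
Conditions: LiN(iPr)2, THF, −78 °C, then Me3SiCl; mCPBA, NaHCO3, CH2Cl2, −20 °C; 1 M HCl, THF, 0 °C
Reagents that add atoms: meta-chloroperbenzoic acid, `O=C(OO)c1cccc(Cl)c1`
Why: Kinetic deprotonation at C8 and O-silylation give the cross-conjugated dienol ether 2; in the Rubottom oxidation the peracid attacks the electron-rich silyl enol ether C8=C9 much faster than the isopropenyl group and anti to the C7 substituent, which sets O8 trans to isopropenyl.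

Step 2
Reactants: 3 hydroxy enone
Product: 4 tert-butyldimethylsilyl ether of 3
Conditions: t-BuMe2SiCl, imidazole, DMF, rt
Reagents that add atoms: tert-butyldimethylsilyl chloride, `CC(C)(C)[Si](C)(C)Cl`
Why: Imidazole-promoted silylation of the secondary hydroxyl; the ether shields the ketol from alkaline peroxide in step 3 and keeps O8 from acting as a directing group in step 7.

Step 3
Reactants: 4 silyloxy enone
Product: 5 epoxy ketone (C5–C10 epoxide, oxygen anti to isopropenyl)
Conditions: 30% H2O2, NaOH (cat.), MeOH, 0 °C
Reagents that add atoms: hydrogen peroxide, `OO`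
Why: Weitz–Scheffer nucleophilic epoxidation touches only the electron-poor enone alkene; the epoxide configuration is of no consequence because C10 becomes trigonal in step 4 and C5 in step 5.

Step 4
Reactants: 5 epoxy ketone
Product: 6 allylic alcohol (C5 carbinol, C9=C10 alkene, C8 silyl ether)
Conditions: N2H4·H2O, AcOH (cat.), MeOH, 0 °C to rt
Reagents that add atoms: none
Why: Wharton transposition: the epoxy hydrazone fragments with loss of N2, the alkene moves to C9=C10 and the oxygen stays on C5, so the oxygenated carbon C8 is now γ to the future carbonyl.

Step 5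
Reactants: 6 allylic alcohol
Product: 7 (4S,5R)-4-[(tert-butyldimethylsilyl)oxy]-2-methyl-5-(prop-1-en-2-yl)cyclohex-2-en-1-one
Conditions: MnO2, CH2Cl2, rt
Reagents that add atoms: none
Why: MnO2 oxidises the secondary allylic alcohol and leaves the silyl ether and the isolated alkene alone.

Step 6
Reactants: 7 enone; 8 vinylmagnesium bromide
Product: 9 (1S,4S,5R)-4-[(tert-butyldimethylsilyl)oxy]-1-ethenyl-2-methyl-5-(prop-1-en-2-yl)cyclohex-2-en-1-ol (hydroxyl cis to isopropenyl)
Conditions: CeCl3, THF, −78 °C
Reagents that add atoms: vinylmagnesium bromide, `C=C[Mg]Br`
Why: Organocerium 1,2-addition (no conjugate addition, little enolisation); as with carvone itself the nucleophile should enter the half-chair on the face away from the C7 isopropenyl group.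

Step 7
Reactants: 9 tertiary allylic alcohol
Product: 10 epoxy alcohol (C9–C10 epoxide on the face of the C5 hydroxyl)
Conditions: VO(acac)2 (cat.), t-BuOOH, CH2Cl2, 0 °C to rt
Reagents that add atoms: tert-butyl hydroperoxide, `CC(C)(C)OO`
Why: Hydroxyl-directed epoxidation: the vanadium alkoxide delivers oxygen to the trisubstituted allylic alkene C9=C10 on the face of the C5 hydroxyl, which is also the face away from the C8 silyl ether; the vinyl group reacts far more slowly and the isopropenyl group is out of reach.

Step 8
Reactants: 10 epoxy alcohol
Product: 11 (2R,3R,4R,5R)-4-[(tert-butyldimethylsilyl)oxy]-2-ethenyl-3-hydroxy-2-methyl-5-(prop-1-en-2-yl)cyclohexan-1-one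
Conditions: BF3·OEt2, CH2Cl2, −78 °C
Reagents that add atoms: none
Why: Semipinacol rearrangement of a 2,3-epoxy alcohol: the Lewis acid opens the epoxide at tertiary C10 while the C5 vinyl group, antiperiplanar to the breaking C10–O bond, shifts to C10 with inversion and C5 becomes the ketone; the shift is stereospecific, so the C10 vinyl ends anti to O9 and C14 syn to it.

Step 9
Reactants: 11 silyloxy hydroxy ketone
Product: 12 (2R,3R,4R,5R)-2-ethenyl-3,4-dihydroxy-2-methyl-5-(prop-1-en-2-yl)cyclohexan-1-one
Conditions: HF·pyridine, THF, 0 °C to rt
Reagents that add atoms: none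
Why: Acidic fluoride cleaves the silyl ether; basic fluoride is avoided because the β-hydroxy ketone could undergo retro-aldol cleavage.

Step 10
Reactants: 12 diol
Product: 13 acetonide ketone (O8 and O9 joined as a trans-fused isopropylidene acetal)
Conditions: 2-methoxypropene, PPTS (cat.), CH2Cl2, 0 °C
Reagents that add atoms: 2-methoxypropene, `COC(C)=C`
Why: Kinetic acetalisation of the trans-diequatorial diol; the trans-fused dioxolane protects both hydroxyls through the basic steps and locks the chair in which isopropenyl, O8, O9 and the C10 vinyl are equatorial and C14 is axial.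

Step 11
Reactants: 13 acetonide ketone; 8 vinylmagnesium bromide
Product: 14 cis-1,2-divinylcyclohexanol (5S,7R,8R,9R,10R; C5 vinyl cis to C10 vinyl)
Conditions: CeCl3, THF, −78 to 0 °C
Reagents that add atoms: vinylmagnesium bromide, `C=C[Mg]Br`
Why: Organocerium 1,2-addition to a hindered, enolisable ketone; in the locked chair the axial C14 blocks the equatorial trajectory, so the nucleophile should enter axially and anti to C14 (the usual course beside an axial angular methyl), giving the C5 vinyl axial and cis to the C10 vinyl.

Step 12
Reactants: 14 cis-1,2-divinylcyclohexanol; 15 iodomethane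
Product: 18 (1(10)Z,4S,7R,8R,9R) ten-membered enone with C5 ketone and C4 methyl, via potassium alkoxide 16 (not isolated), via potassium enolate 17 (not isolated)
Conditions: KH, 18-crown-6, THF, 0 °C to rt; then MeI, −78 to −20 °C
Reagents that add atoms: iodomethane, `CI`
Why: KH with 18-crown-6 turns 14 into the free alkoxide 16, whose [3,3] sigmatropic shift (anionic oxy-Cope rearrangement) forms C2–C3, breaks C5–C10 and gives the ten-membered enolate 17 regiospecifically at C4=C5; iodomethane then forms C4–C15. The closest known reaction type is the anionic oxy-Cope ring expansion of 1,2-divinylcyclohexanols to cyclodec-5-enones with alkylation of the enolate in the same flask. The ten-membered ring is made by four-carbon ring enlargement through a six-membered chair transition state, not by cyclisation. In that chair the acetonide-locked cyclohexane holds the C10 vinyl equatorial and the C5 vinyl axial, a cis-decalin-like array, so C9 ends cis to C2 (Z alkene) and 17 is released folded like a cis-decalin with ring A lying over ring B. The new stereocentre C4 is controlled by this fold: the concave face of C4 is covered by the axial hydrogens on C7 and C9 and by C1 and C2, so the electrophile should enter on the convex face, which gives 4S with C15 equatorial on the chair-like ring A. The step needs C- instead of O-methylation (soft electrophile, low temperature), a single methylation (no excess of base) and this facial selectivity; the last holds as long as 17 reacts in the fold in which it is formed, which with ring B locked and all substituents equatorial should also be its resting conformation. C7, C8 and C9 are not involved and keep their configuration.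

Step 13
Reactants: 18 enone
Product: 19 (5R) alcohol of 18
Conditions: NaBH4, MeOH, −20 °C
Reagents that add atoms: none
Why: Hydride reduction from the ring periphery: in the cis-decalin-like fold the convex face of C5 is open, so hydrogen should end up outside and O5 turned inwards towards C10, which is the 5R carbinol; NaBH4 leaves alkenes and acetonide untouched.

Step 14
Reactants: 19 alcohol
Product: 20 iodo ether (O bridge C5–C10, iodine on C1 anti to the new C10–O bond)
Conditions: I2, NaHCO3, MeCN, 0 °C, dark
Reagents that add atoms: iodine, `II`
Why: Transannular iodoetherification: iodonium formation is reversible on both alkenes but only the C1=C10 iodonium has a nucleophile within reach; O5 should open it from inside the ring at tertiary C10 (Markovnikov, anti to iodine), a closure that is 7-exo for ring B and 7-endo for ring A. From the 5R carbinol only the cis-bridged ether with 10S can form without an in,out bicycle.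

Step 15
Reactants: 20 iodo ether
Product: 21 bridged ether (4S,5R,7R,8R,9S,10R; 11-oxabicyclo[4.4.1]undecane core with C8/C9 acetonide and C7 isopropenyl)
Conditions: Bu3SnH, AIBN (cat.), toluene, 80 °C
Reagents that add atoms: none
Why: Radical chain reduction of the secondary iodide; hydrogen transfer to the C1 radical is much faster than addition to the distant isopropenyl group, and the step removes the one stereocentre that is not in the target.

Step 16
Reactants: 21 bridged ether
Product: 23 enal (C12 aldehyde, C13 methylene), via allylic alcohol 22 (not isolated)
Conditions: SeO2 (cat.), t-BuOOH, CH2Cl2, rt; then MnO2, CH2Cl2, rt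
Reagents that add atoms: selenium dioxide, `O=[Se]=O`; tert-butyl hydroperoxide, `CC(C)(C)OO`
Why: Allylic oxidation with SeO2 (ene reaction, then 2,3-sigmatropic shift): the isopropenyl group is now the only alkene, and in a 1,1-disubstituted alkene the methyl group is oxidised in preference to the methine C7–H, giving 22 with some aldehyde; MnO2 takes the mixture to 23.

Step 17
Reactants: 23 enal
Product: 24 acrylic acid
Conditions: NaClO2, NaH2PO4, 2-methyl-2-butene, t-BuOH/H2O, 0 °C to rt
Reagents that add atoms: sodium chlorite, `[Na+].[O-]Cl=O`
Why: Pinnick oxidation of the enal; 2-methyl-2-butene takes up the hypochlorous acid so that the alkene is not chlorinated, and the buffered medium spares the acetonide.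

Step 18
Reactants: 24 acrylic acid
Product: 26 hydroxy lactone (C9 hydroxyl free), via dihydroxy acid 25 (not isolated)
Conditions: 1 M HCl, THF, rt to 40 °C
Reagents that add atoms: none
Why: Aqueous acid hydrolyses the strained trans-fused acetonide to 25, and the acid then closes onto neighbouring O8 (5-exo-trig lactonisation, trans-fused five-membered ring) in preference to O9, which could only give a bridged six-membered lactone; dilute acid should not ionise the tertiary bridge ether.

Step 19
Reactants: 26 hydroxy lactone; 27 3-methylbutanoic anhydride
Product: 28 target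
Conditions: DMAP (cat.), pyridine, CH2Cl2, 0 °C to rt
Reagents that add atoms: 3-methylbutanoic anhydride, `CC(C)CC(=O)OC(=O)CC(C)C`
Why: DMAP-catalysed acylation of the one free hydroxyl; the alcohol is hindered by quaternary C10, hence the nucleophilic catalyst, and the weakly basic medium leaves the α-methylene lactone intact.

## Compound list

1 | (S)-carvone, (5S)-2-methyl-5-(prop-1-en-2-yl)cyclohex-2-en-1-one | `CC1=CC[C@@H](CC1=O)C(=C)C` | starting material
2 | trimethylsilyl dienol ether of 1 (C9–OSiMe3, C8=C9 and C5=C10) | `CC1=CC[C@H](C(C)=C)C=C1O[Si](C)(C)C` | intermediate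
3 | (5R,6R)-6-hydroxy-2-methyl-5-(prop-1-en-2-yl)cyclohex-2-en-1-one | `CC1=CC[C@H](C(C)=C)[C@@H](O)C1=O` | intermediate
4 | tert-butyldimethylsilyl ether of 3 | `CC1=CC[C@H](C(C)=C)[C@@H](O[Si](C)(C)C(C)(C)C)C1=O` | intermediate
5 | epoxy ketone, C5–C10 epoxide anti to isopropenyl | `O=C1[C@H](O[Si](C)(C)C(C)(C)C)[C@@H](C(C)=C)C[C@@H]2O[C@]12C` | intermediate
6 | allylic alcohol, C5 carbinol, C9=C10 alkene | `CC1=C[C@H](O[Si](C)(C)C(C)(C)C)[C@@H](C(C)=C)C[C@@H]1O` | intermediate
7 | (4S,5R)-4-[(tert-butyldimethylsilyl)oxy]-2-methyl-5-(prop-1-en-2-yl)cyclohex-2-en-1-one | `CC1=C[C@H](O[Si](C)(C)C(C)(C)C)[C@@H](C(C)=C)CC1=O` | intermediate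
8 | vinylmagnesium bromide | `C=C[Mg]Br` | starting material
9 | (1S,4S,5R)-4-[(tert-butyldimethylsilyl)oxy]-1-ethenyl-2-methyl-5-(prop-1-en-2-yl)cyclohex-2-en-1-ol | `CC1=C[C@H](O[Si](C)(C)C(C)(C)C)[C@@H](C(C)=C)C[C@]1(O)C=C` | intermediate
10 | epoxy alcohol, C9–C10 epoxide cis to the C5 hydroxyl | `C[C@]12O[C@H]1[C@H](O[Si](C)(C)C(C)(C)C)[C@@H](C(C)=C)C[C@]2(O)C=C` | intermediate
11 | (2R,3R,4R,5R)-4-[(tert-butyldimethylsilyl)oxy]-2-ethenyl-3-hydroxy-2-methyl-5-(prop-1-en-2-yl)cyclohexan-1-one | `O=C1C[C@H](C(C)=C)[C@@H](O[Si](C)(C)C(C)(C)C)[C@H](O)[C@@]1(C)C=C` | intermediate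
12 | (2R,3R,4R,5R)-2-ethenyl-3,4-dihydroxy-2-methyl-5-(prop-1-en-2-yl)cyclohexan-1-one | `O=C1C[C@H](C(C)=C)[C@@H](O)[C@H](O)[C@@]1(C)C=C` | intermediate
13 | acetonide ketone, trans-fused C8/C9 isopropylidene acetal of 12 | `O=C1C[C@H](C(C)=C)[C@H]2OC(C)(C)O[C@@H]2[C@@]1(C)C=C` | intermediate
14 | cis-1,2-divinylcyclohexanol (5S,7R,8R,9R,10R) with C8/C9 acetonide and C7 isopropenyl | `C=C(C)[C@H]1C[C@](O)(C=C)[C@](C)(C=C)[C@H]2OC(C)(C)O[C@H]12` | intermediate
15 | iodomethane | `CI` | starting material
16 | potassium alkoxide of 14 | `C=C(C)[C@H]1C[C@]([O-])(C=C)[C@](C)(C=C)[C@H]2OC(C)(C)O[C@H]12.[K+]` | intermediate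
17 | potassium enolate, ten-membered ring, C4=C5 enolate, (Z)-C1=C10 | `C=C(C)[C@H]1C/C([O-])=C/CC/C=C(C)\[C@H]2OC(C)(C)O[C@H]12.[K+]` | intermediate
18 | (1(10)Z,4S,7R,8R,9R) ten-membered enone, C5 ketone, C4 methyl, C8/C9 acetonide, C7 isopropenyl | `C=C(C)[C@H]1CC(=O)[C@@H](C)CC/C=C(C)\[C@H]2OC(C)(C)O[C@H]12` | intermediate
19 | (5R) alcohol of 18 | `C=C(C)[C@H]1C[C@@H](O)[C@@H](C)CC/C=C(C)\[C@H]2OC(C)(C)O[C@H]12` | intermediate
20 | iodo ether, C5–O–C10 bridge, C1 iodide anti to C10–O | `C=C(C)[C@H]1C[C@H]2O[C@](C)([C@@H](I)CC[C@@H]2C)[C@H]3OC(C)(C)O[C@H]13` | intermediate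
21 | bridged ether (4S,5R,7R,8R,9S,10R) with C8/C9 acetonide and C7 isopropenyl | `C=C(C)[C@H]1C[C@H]2O[C@](C)(CCC[C@@H]2C)[C@H]3OC(C)(C)O[C@H]13` | intermediate
22 | allylic alcohol, C12 hydroxymethyl on the C11=C13 alkene | `C=C(CO)[C@H]1C[C@H]2O[C@](C)(CCC[C@@H]2C)[C@H]3OC(C)(C)O[C@H]13` | intermediate
23 | enal, C12 aldehyde | `C=C(C=O)[C@H]1C[C@H]2O[C@](C)(CCC[C@@H]2C)[C@H]3OC(C)(C)O[C@H]13` | intermediate
24 | acrylic acid | `C=C(C(=O)O)[C@H]1C[C@H]2O[C@](C)(CCC[C@@H]2C)[C@H]3OC(C)(C)O[C@H]13` | intermediate
25 | dihydroxy acid | `C=C(C(=O)O)[C@H]1C[C@H]2O[C@](C)(CCC[C@@H]2C)[C@@H](O)[C@@H]1O` | intermediate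
26 | hydroxy lactone, 12,8-olide with free C9 hydroxyl | `C=C1C(=O)O[C@@H]2[C@@H]1C[C@H]1O[C@](C)(CCC[C@@H]1C)[C@H]2O` | intermediate
27 | 3-methylbutanoic (isovaleric) anhydride | `CC(C)CC(=O)OC(=O)CC(C)C` | starting material
28 | CNP0274454.1 (4S,5R,7R,8R,9S,10R) | `C=C1C(=O)O[C@@H]2[C@@H]1C[C@H]1O[C@](C)(CCC[C@@H]1C)[C@H]2OC(=O)CC(C)C` | target

## Step count and least certain steps

Total step count: 19. Longest linear sequence: 19 steps, from 1 to 28 (8, 15 and 27 are bought).

**Step 12 (key step).**
- Risk: loss of facial selectivity at C4. A (Z)-cyclodecenone enolate can change its fold before it is methylated, and the other fold exposes the other face. O-methylation and a second methylation by proton exchange between product and enolate are lesser risks.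
- Fallback, from 13 back to 18: the C4 methyl is brought in on the Grignard reagent. CH2=C(CH3)MgBr with CeCl3 is added to 13 to give the 2-propenyl carbinol F1. KH and 18-crown-6 then give the C4-methylated enolate directly. A cold kinetic proton quench (2,6-di-tert-butylphenol, −78 °C) lets hydrogen, not carbon, enter on the exposed face. This reverses the sense at C4 relative to methylation and removes the C/O-alkylation question.
- In addition, the C4 epimer of 18 can be returned to the mixture by base equilibration through the ketone.

**Step 13.**
- Risk: poor facial selectivity of hydride delivery, because the carbonyl group of 18 can swing through the ring. The 5S carbinol cannot close to the cis-bridged ether with the right C10 configuration.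
- Fallback, from 18 back to 19: the unwanted carbinol, the (5S) alcohol F2, is inverted by a Mitsunobu reaction with 4-nitrobenzoic acid (PPh3, diisopropyl azodicarboxylate) to the (5R) 4-nitrobenzoate F3. Methanolysis (K2CO3, MeOH) gives 19.

**Step 14.**
- Risk: slow transannular closure if the resting conformer of 19 holds O5 away from C10. Iodine would then be consumed at the isopropenyl group, or O5 would attack C1 to give the six-membered ether.
- Fallback, from 19 back to 21: the C1=C10 alkene is epoxidised from the outer face (mCPBA, NaHCO3, CH2Cl2, −20 °C; a trisubstituted alkene reacts before a 1,1-disubstituted one) to the 1,10-epoxide F4. A catalytic sulfonic acid opens F4 transannularly at tertiary C10 with inversion, giving the bridged ether with a C1 hydroxyl F5. The C1 hydroxyl is removed by Barton–McCombie deoxygenation through the S-methyl xanthate F6 (NaH, CS2, MeI; then Bu3SnH, AIBN).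

**Step 11.**
- Risk: enolisation of the hindered ketone at C6 by the basic reagent instead of addition. Incomplete axial selectivity is the lesser risk.
- Fallback, from 13 back to 14: the slimmer and less basic HC≡CMgBr with CeCl3 gives the ethynyl carbinol F7 by the same axial entry. Semihydrogenation (H2, Pd/CaCO3 poisoned with Pb(OAc)2, quinoline) then gives 14.

**Step 16.**
- Risk: competing oxidation at the tertiary allylic C7–H, over-oxidation, or slow loss of the acetonide to the acidic selenium species.
- Fallback, from 21 back to 22: the isopropenyl group is epoxidised (mCPBA, NaHCO3) to the epoxide F8, formed as both C11 epimers. Al(OiPr)3 in refluxing toluene isomerises F8 to the allylic alcohol 22, which is taken on with MnO2 as in the route.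

## Further compounds

F1 | step 12 | 2-propenyl carbinol, C5 isopropenyl analogue of 14 | `C=C(C)[C@H]1C[C@](O)(C(C)=C)[C@](C)(C=C)[C@H]2OC(C)(C)O[C@H]12`
F2 | step 13 | (5S) alcohol, C5 epimer of 19 | `C=C(C)[C@H]1C[C@H](O)[C@@H](C)CC/C=C(C)\[C@H]2OC(C)(C)O[C@H]12`
F3 | step 13 | (5R) 4-nitrobenzoate of 19 | `C=C(C)[C@H]1C[C@@H](OC(=O)c3ccc(cc3)[N+](=O)[O-])[C@@H](C)CC/C=C(C)\[C@H]2OC(C)(C)O[C@H]12`
F4 | step 14 | 1,10-epoxide of 19, oxygen on the outer face | `C=C(C)[C@H]1C[C@@H](O)[C@@H](C)CC[C@@H]3O[C@]3(C)[C@H]2OC(C)(C)O[C@H]12`
F5 | step 14 | bridged ether with C1 hydroxyl | `C=C(C)[C@H]1C[C@H]2O[C@](C)([C@@H](O)CC[C@@H]2C)[C@H]3OC(C)(C)O[C@H]13`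
F6 | step 14 | S-methyl xanthate of F5 | `C=C(C)[C@H]1C[C@H]2O[C@](C)([C@@H](OC(=S)SC)CC[C@@H]2C)[C@H]3OC(C)(C)O[C@H]13`
F7 | step 11 | ethynyl carbinol, C5 ethynyl analogue of 14 | `C=C(C)[C@H]1C[C@](O)(C#C)[C@](C)(C=C)[C@H]2OC(C)(C)O[C@H]12`
F8 | step 16 | 11,13-epoxide of 21, both C11 epimers | `CC1(CO1)[C@H]2C[C@H]3O[C@](C)(CCC[C@@H]3C)[C@H]4OC(C)(C)O[C@H]24`
A1 | alternative 1 | N-acyloxyphthalimide of the ring A acetic acid with the (phenylsulfonyl)methyl acrylate chain | `O=C(C[C@H]1O[C@](C)(CCC[C@@H]1C)[C@@H](OC(=O)CC(C)C)[C@H](O[Si](C)(C)C(C)(C)C)C=C(CS(=O)(=O)c1ccccc1)C(=O)OC)ON1C(=O)c2ccccc2C1=O`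
A2 | alternative 1 | ring B closed, acrylate on C7, silyl ether on C8, isovalerate on C9 | `COC(=O)C(=C)[C@H]1C[C@H]2O[C@](C)(CCC[C@@H]2C)[C@@H](OC(=O)CC(C)C)[C@@H]1O[Si](C)(C)C(C)(C)C`
A3 | alternative 2 | C5 4-nitroperbenzoate of the trans-decalin lactone | `C1C(=O)O[C@@H]2[C@@H]1C[C@]1(OOC(=O)c3ccc(cc3)[N+](=O)[O-])[C@](C)(CCC[C@@H]1C)[C@H]2O[Si](C)(C)C(C)(C)C`
A4 | alternative 2 | C5 bridgehead 4-nitrobenzoate of the oxygen-bridged lactone | `C1C(=O)O[C@@H]2[C@@H]1C[C@@]1(OC(=O)c3ccc(cc3)[N+](=O)[O-])O[C@](C)(CCC[C@@H]1C)[C@H]2O[Si](C)(C)C(C)(C)C`
A5 | alternative 3 | ring A oxepane with the 2-(bromomethyl)acrylate on the C5 arm and the C8 aldehyde on the C10 arm | `COC(=O)C(CBr)=CC[C@H]1O[C@](C)(CCC[C@@H]1C)[C@@H](OCc1ccc(OC)cc1)C=O`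
A6 | alternative 3 | C9 4-methoxybenzyl ether of the tricyclic α-methylene lactone | `C=C1C(=O)O[C@@H]2[C@@H]1C[C@H]1O[C@](C)(CCC[C@@H]1C)[C@H]2OCc1ccc(OC)cc1`
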